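**Retrosynthetic overview**
- The C8 prenyl group comes from cross-metathesis of an 8-allyl group, which is placed by aromatic Claisen rearrangement of the 7-O-allyl ether (C6 is blocked by OMe, so only C8 is open).
- The pyranone ring (the only ring built) is closed last in the core synthesis, by acid cyclisation of a 2-hydroxyaryl β-keto dimethyl acetal.
- That acetal comes from a Tl(III) oxidative 1,2-aryl shift of a 2',4'-bis(benzyloxy)chalcone.
- The chalcone comes from a Claisen–Schmidt aldol condensation of 2,4-bis(benzyloxy)-5-methoxyacetophenone with veratraldehyde (the key C–C bond, joining the A- and B-ring fragments).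
- The acetophenone comes from 4-methoxyresorcinol (C-acetylation, O-benzylation), which comes from isovanillin by Baeyer–Villiger oxidation.

Assumption: the target is achiral (no stereocentre), so no enantiocontrol is needed; the only stereo-elements on the way (the E-alkene of the chalcone and racemic sp3 centres in intermediates) are destroyed later.

**Route**

Step 1
Reactants: 1 isovanillin (3-hydroxy-4-methoxybenzaldehyde)
Product: 2 5-formyl-2-methoxyphenyl acetate (3-acetoxy-4-methoxybenzaldehyde)
Conditions: Ac2O (1.2 equiv), pyridine, DMAP (cat.), CH2Cl2, 0 °C to rt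
Reagents that add atoms: acetic anhydride, CC(=O)OC(C)=O
Why: Routine O-acetylation (nucleophilic acyl substitution) masks the phenol so the peracid step is clean.

Step 2
Reactants: 2 5-formyl-2-methoxyphenyl acetate
Product: 4 4-methoxybenzene-1,3-diol (4-methoxyresorcinol), via 3-acetoxy-4-methoxyphenyl formate 3 (not isolated)
Conditions: mCPBA (1.3 equiv), CH2Cl2, 0 °C to rt; evaporate; then MeOH, conc. HCl (cat.), 50 °C, N2
Reagents that add atoms: 3-chloroperoxybenzoic acid (mCPBA), OOC(=O)c1cccc(Cl)c1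
Why: Baeyer–Villiger (Dakin-type) oxidation in which the para-methoxy aryl group migrates in preference to H, followed by acid-catalysed methanolysis of both aryl esters under non-basic conditions that protect the air-sensitive resorcinol.

Step 3
Reactants: 4 4-methoxybenzene-1,3-diol
Product: 5 1-(2,4-dihydroxy-5-methoxyphenyl)ethan-1-one
Conditions: AcOH (1.5 equiv), BF3·OEt2 (Lewis-acid promoter and medium), 90 °C, 2 h; aq. NaOAc work-up
Reagents that add atoms: acetic acid, CC(=O)O
Why: Friedel–Crafts (Nencki-type) C-acylation of a resorcinol goes ortho to one OH and para to the other (C6), because C2 is flanked by two OH groups and C5 is not activated.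

Step 4
Reactants: 5 1-(2,4-dihydroxy-5-methoxyphenyl)ethan-1-one
Product: 6 1-[2,4-bis(benzyloxy)-5-methoxyphenyl]ethan-1-one
Conditions: BnBr (2.5 equiv), K2CO3 (3 equiv), KI (cat.), DMF, 80 °C
Reagents that add atoms: benzyl bromide, BrCc1ccccc1
Why: Williamson ether synthesis; heating in DMF also alkylates the chelated 2-OH, and full protection removes any free phenol before the aldol and Tl(III) steps.

Step 5
Reactants: 6 1-[2,4-bis(benzyloxy)-5-methoxyphenyl]ethan-1-one; 7 3,4-dimethoxybenzaldehyde (veratraldehyde)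
Product: 9 (E)-1-[2,4-bis(benzyloxy)-5-methoxyphenyl]-3-(3,4-dimethoxyphenyl)prop-2-en-1-one, via aldol adduct 8 (not isolated)
Conditions: KOH (50% aq.), EtOH, rt, 24–48 h
Reagents that add atoms: none
Why: Claisen–Schmidt crossed aldol condensation between a methyl ketone enolate and a non-enolisable aldehyde, with E1cB dehydration giving the thermodynamically favoured E-enone.

Step 6
Reactants: 9 (E)-1-[2,4-bis(benzyloxy)-5-methoxyphenyl]-3-(3,4-dimethoxyphenyl)prop-2-en-1-one
Product: 10 1-[2,4-bis(benzyloxy)-5-methoxyphenyl]-2-(3,4-dimethoxyphenyl)-3,3-dimethoxypropan-1-one (racemic)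
Conditions: Tl(NO3)3·3H2O (1.2 equiv), MeOH–CHCl3 (4:1), rt, 12 h; aq. NaHCO3/Na2SO3 quench
Reagents that add atoms: methanol, CO
Why: Thallium(III) nitrate oxidative rearrangement of a chalcone: methoxythallation at the benzylic carbon, 1,2-shift of the electron-rich veratryl group as Tl(I) leaves, and capture of the oxocarbenium by MeOH; the new centre is racemic and is lost in step 7.

Step 7
Reactants: 10 1-[2,4-bis(benzyloxy)-5-methoxyphenyl]-2-(3,4-dimethoxyphenyl)-3,3-dimethoxypropan-1-one
Product: 12 7-hydroxy-6-methoxy-3-(3,4-dimethoxyphenyl)-4H-chromen-4-one (cladrastin), via debenzylated keto acetal 11 (not isolated)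
Conditions: H2 (1 atm), 10% Pd/C, MeOH–EtOAc, rt; filter; then conc. HCl (cat.), MeOH, reflux, 1 h
Reagents that add atoms: none
Why: Hydrogenolysis of both benzyl ethers is done before any chromone C2=C3 bond exists, then acid-catalysed acetal exchange with the 2-OH and elimination of methanol closes the pyranone ring with the 7-OH already free.

Step 8
Reactants: 12 7-hydroxy-6-methoxy-3-(3,4-dimethoxyphenyl)-4H-chromen-4-one
Product: 13 7-(allyloxy)-6-methoxy-3-(3,4-dimethoxyphenyl)-4H-chromen-4-one
Conditions: allyl bromide (1.5 equiv), K2CO3 (2 equiv), acetone, reflux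
Reagents that add atoms: allyl bromide, C=CCBr
Why: Williamson O-allylation of the only free (and acidic) phenol.

Step 9
Reactants: 13 7-(allyloxy)-6-methoxy-3-(3,4-dimethoxyphenyl)-4H-chromen-4-one
Product: 15 8-allyl-7-hydroxy-6-methoxy-3-(3,4-dimethoxyphenyl)-4H-chromen-4-one, via Claisen dienone 14 (not isolated)
Conditions: PhNEt2, 200–210 °C, Ar, 4 h
Reagents that add atoms: none
Why: Aromatic Claisen [3,3]-sigmatropic rearrangement delivers the allyl group to C8, the only unsubstituted ortho position, and the dienone re-aromatises by tautomerisation.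

Step 10
Reactants: 15 8-allyl-7-hydroxy-6-methoxy-3-(3,4-dimethoxyphenyl)-4H-chromen-4-one
Product: 16 7-hydroxy-6-methoxy-3-(3,4-dimethoxyphenyl)-8-(3-methylbut-2-en-1-yl)-4H-chromen-4-one (target)
Conditions: Grubbs II (5 mol %), 2-methyl-2-butene (large excess), CH2Cl2, 40 °C, sealed tube
Reagents that add atoms: 2-methyl-2-butene, CC=C(C)C
Why: Olefin cross-metathesis of a terminal allyl arene with excess 2-methyl-2-butene gives the prenyl group and volatile propene, and leaves the phenol and the electron-poor chromone C2=C3 bond untouched.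

**Compound list**

1 | isovanillin (3-hydroxy-4-methoxybenzaldehyde) | COc1ccc(C=O)cc1O | starting material
2 | 5-formyl-2-methoxyphenyl acetate | COc1ccc(C=O)cc1OC(C)=O | intermediate
3 | 3-acetoxy-4-methoxyphenyl formate | COc1ccc(OC=O)cc1OC(C)=O | intermediate (not isolated)
4 | 4-methoxybenzene-1,3-diol | COc1ccc(O)cc1O | intermediate
5 | 1-(2,4-dihydroxy-5-methoxyphenyl)ethan-1-one | CC(=O)c1cc(OC)c(O)cc1O | intermediate
6 | 1-[2,4-bis(benzyloxy)-5-methoxyphenyl]ethan-1-one | CC(=O)c1cc(OC)c(OCc2ccccc2)cc1OCc1ccccc1 | intermediate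
7 | 3,4-dimethoxybenzaldehyde (veratraldehyde) | COc1ccc(C=O)cc1OC | starting material
8 | 1-[2,4-bis(benzyloxy)-5-methoxyphenyl]-3-(3,4-dimethoxyphenyl)-3-hydroxypropan-1-one (racemic aldol adduct) | COc1ccc(C(O)CC(=O)c2cc(OC)c(OCc3ccccc3)cc2OCc2ccccc2)cc1OC | intermediate (not isolated)
9 | (E)-1-[2,4-bis(benzyloxy)-5-methoxyphenyl]-3-(3,4-dimethoxyphenyl)prop-2-en-1-one | COc1ccc(/C=C/C(=O)c2cc(OC)c(OCc3ccccc3)cc2OCc2ccccc2)cc1OC | intermediate
10 | 1-[2,4-bis(benzyloxy)-5-methoxyphenyl]-2-(3,4-dimethoxyphenyl)-3,3-dimethoxypropan-1-one (racemic) | COc1ccc(C(C(OC)OC)C(=O)c2cc(OC)c(OCc3ccccc3)cc2OCc2ccccc2)cc1OC | intermediate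
11 | 1-(2,4-dihydroxy-5-methoxyphenyl)-2-(3,4-dimethoxyphenyl)-3,3-dimethoxypropan-1-one (racemic) | COc1ccc(C(C(OC)OC)C(=O)c2cc(OC)c(O)cc2O)cc1OC | intermediate (not isolated)
12 | 7-hydroxy-6-methoxy-3-(3,4-dimethoxyphenyl)-4H-chromen-4-one (cladrastin) | COc1ccc(-c2coc3cc(O)c(OC)cc3c2=O)cc1OC | intermediate
13 | 7-(allyloxy)-6-methoxy-3-(3,4-dimethoxyphenyl)-4H-chromen-4-one | COc1ccc(-c2coc3cc(OCC=C)c(OC)cc3c2=O)cc1OC | intermediate
14 | 8-allyl-6-methoxy-3-(3,4-dimethoxyphenyl)-8H-chromene-4,7-dione (racemic Claisen dienone) | COc1ccc(C2=COC3=C(C=C(OC)C(=O)C3CC=C)C2=O)cc1OC | intermediate (not isolated)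
15 | 8-allyl-7-hydroxy-6-methoxy-3-(3,4-dimethoxyphenyl)-4H-chromen-4-one | COc1ccc(-c2coc3c(CC=C)c(O)c(OC)cc3c2=O)cc1OC | intermediate
16 | 7-hydroxy-6-methoxy-3-(3,4-dimethoxyphenyl)-8-(3-methylbut-2-en-1-yl)-4H-chromen-4-one | COc1ccc(-c2coc3c(CC=C(C)C)c(O)c(OC)cc3c2=O)cc1OC | target

**Totals**

Total step count: 10. Longest linear sequence: 10 steps (1 to 16); veratraldehyde 7 enters at step 5.

**Steps most likely to fail, with fallbacks**

Step 6 (Tl(III) oxidative rearrangement; the electron-rich A-ring may be over-oxidised or the aryl shift may be incomplete). The fallback sets out from 9 and comes back at 12. Weitz–Scheffer epoxidation of chalcone 9 (30% H2O2, aq. NaOH, MeOH–THF, 0 °C to rt) gives the racemic trans-epoxide [2,4-bis(benzyloxy)-5-methoxyphenyl][3-(3,4-dimethoxyphenyl)oxiran-2-yl]methanone F1. BF3·OEt2 in CH2Cl2 at 0 °C opens it at the veratryl-stabilised benzylic carbon, and a 1,2-acyl shift gives 3-[2,4-bis(benzyloxy)-5-methoxyphenyl]-2-(3,4-dimethoxyphenyl)-3-oxopropanal F2. Hydrogenolysis (H2, Pd/C, EtOAc) followed by brief warming with HCl in MeOH cyclodehydrates the freed 2-hydroxyaryl keto-aldehyde to 12. This route is thallium-free and keeps the same aldol bond construction.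

Step 9 (thermal Claisen at about 200 °C; decomposition or incomplete conversion). The fallback sets out from 12 and comes back at 16. O-Alkylation of 12 with 3-chloro-3-methylbut-1-yne (K2CO3, KI, CuI cat., acetone, reflux) gives 7-[(2-methylbut-3-yn-2-yl)oxy]-6-methoxy-3-(3,4-dimethoxyphenyl)-4H-chromen-4-one F3. Lindlar semi-hydrogenation (H2, Pd/CaCO3–Pb, quinoline, EtOAc) gives 7-[(2-methylbut-3-en-2-yl)oxy]-6-methoxy-3-(3,4-dimethoxyphenyl)-4H-chromen-4-one F4. This 1,1-dimethylallyl ether undergoes Claisen rearrangement at only 120–130 °C (PhNEt2 or xylene) and places the prenyl group directly at C8, giving 16 without the allyl intermediate or the metathesis.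

Step 10 (cross-metathesis; Ru-hydride isomerisation of the o-allylphenol to the propenyl arene, or stalling by phenol/carbonyl chelation). The fallback sets out from 12 and comes back at 16. Iodination of 12 (NIS, DMF, rt) occurs ortho to the phenol at C8, the only free position on the A-ring next to OH, to give 7-hydroxy-8-iodo-6-methoxy-3-(3,4-dimethoxyphenyl)-4H-chromen-4-one F5. Stille coupling with tributyl(3-methylbut-2-en-1-yl)stannane (Pd(PPh3)4, DMF, 90 °C) then gives 16; the linear (α) coupling product is expected to dominate, with some reverse-prenyl isomer possible.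

**Further compounds**

F1 | step 6 | [2,4-bis(benzyloxy)-5-methoxyphenyl][3-(3,4-dimethoxyphenyl)oxiran-2-yl]methanone (racemic trans; one enantiomer drawn) | COc1ccc([C@H]2O[C@@H]2C(=O)c2cc(OC)c(OCc3ccccc3)cc2OCc2ccccc2)cc1OC
F2 | step 6 | 3-[2,4-bis(benzyloxy)-5-methoxyphenyl]-2-(3,4-dimethoxyphenyl)-3-oxopropanal (racemic, enolisable) | COc1ccc(C(C=O)C(=O)c2cc(OC)c(OCc3ccccc3)cc2OCc2ccccc2)cc1OC
F3 | step 9 | 7-[(2-methylbut-3-yn-2-yl)oxy]-6-methoxy-3-(3,4-dimethoxyphenyl)-4H-chromen-4-one | COc1ccc(-c2coc3cc(OC(C)(C)C#C)c(OC)cc3c2=O)cc1OC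
F4 | step 9 | 7-[(2-methylbut-3-en-2-yl)oxy]-6-methoxy-3-(3,4-dimethoxyphenyl)-4H-chromen-4-one | COc1ccc(-c2coc3cc(OC(C)(C)C=C)c(OC)cc3c2=O)cc1OC
F5 | step 10 | 7-hydroxy-8-iodo-6-methoxy-3-(3,4-dimethoxyphenyl)-4H-chromen-4-one | COc1ccc(-c2coc3c(I)c(O)c(OC)cc3c2=O)cc1OC
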